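## Retrosynthetic overview

1. The only ring, the 14-membered carbocycle, is formed last: C9–C10 is closed by intramolecular alkylation of a C10 allylic sulfone anion with a C9 allylic bromide, then the sulfone and the silyl group are removed.
2. The seco chain is opened at C3=C4: a Z-selective Ando olefination joins aldehyde 20 to phosphonate 19 (fragment C), and the ester later becomes the CH2OH group.
3. The C1–C15 bond and the only stereocentre come from an intermolecular organocatalytic Michael addition of nitroalkane 14 (fragment B) to enal 9 (fragment A); the nitro group then becomes C=O (Nef) and C=CH2.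
4. Fragment A comes from nerol (its Z alkene becomes C11=C12); fragments B and C both come from 5-bromo-2-methylpent-2-ene (SeO2 oxidation sets the E C7=C8 alkene).

Assumption: atoms are numbered as in the target SMILES, ring C1 (stereocentre) to C14, C15 the side-chain carbon on C1; read this way the target is 1R, C3=C4 Z (CH2OH cis to C2), C7=C8 E, C11=C12 Z.

## Route

Step 1
Reactants: 1 nerol
Product: 2 (2Z)-1-bromo-3,7-dimethylocta-2,6-diene
Conditions: PBr3 (0.4 equiv), Et2O, −10 °C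
Reagents that add atoms: phosphorus tribromide (BrP(Br)Br)
Why: Alcohol-to-bromide substitution with PBr3 at low temperature converts the primary allylic alcohol without allylic transposition and keeps the Z alkene.

Step 2
Reactants: 2 neryl bromide; 3 sodium benzenesulfinate
Product: 4 {[(2Z)-3,7-dimethylocta-2,6-dien-1-yl]sulfonyl}benzene
Conditions: DMF, rt
Reagents that add atoms: none
Why: SN2 S-alkylation of the sulfinate by the primary allylic bromide installs the sulfone that later stabilises the ring-closing carbanion.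

Step 3
Reactants: 4 neryl phenyl sulfone
Product: 5 2,2-dimethyl-3-[(3Z)-3-methyl-5-(phenylsulfonyl)pent-3-en-1-yl]oxirane
Conditions: mCPBA, NaHCO3, CH2Cl2, 0 °C
Reagents that add atoms: mCPBA (OOC(=O)c1cccc(Cl)c1)
Why: Prilezhaev epoxidation is selective for the electron-rich distal alkene because the allylic sulfone deactivates the other one; the racemic epoxide centre is destroyed in step 4.

Step 4
Reactants: 5 epoxide
Product: 7 (4Z)-4-methyl-6-(phenylsulfonyl)hex-4-enal, via diol 6 (not isolated)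
Conditions: H5IO6, THF/H2O, 0 °C → rt
Reagents that add atoms: none
Why: Acid-mediated epoxide hydrolysis (water opens the tertiary carbon) followed by Malaprade glycol cleavage releases the aldehyde, which keeps the former epoxide oxygen, and acetone.

Step 5
Reactants: 7 aldehyde; 8 (triphenylphosphoranylidene)acetaldehyde
Product: 9 (2E,6Z)-6-methyl-8-(phenylsulfonyl)octa-2,6-dienal
Conditions: toluene, 80 °C
Reagents that add atoms: none
Why: Wittig olefination with the stabilised formyl ylide gives the E enal and adds C2 and C3.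

Step 6
Reactants: 10 5-bromo-2-methylpent-2-ene
Product: 12 5-methylhex-4-en-1-ol, via Grignard reagent 11 (not isolated)
Conditions: Mg, THF, reflux; (CH2O)n, 0 °C → rt; aq. NH4Cl
Reagents that add atoms: paraformaldehyde, reacting as formaldehyde (C=O)
Why: Grignard addition to formaldehyde gives the one-carbon-homologated primary alcohol.

Step 7
Reactants: 12 5-methylhex-4-en-1-ol
Product: 13 6-iodo-2-methylhex-2-ene
Conditions: I2, PPh3, imidazole, CH2Cl2, 0 °C → rt
Reagents that add atoms: iodine (II)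
Why: Appel-type iodination (Garegg–Samuelsson conditions) converts the primary alcohol to the iodide by SN2 on the alkoxyphosphonium ion.

Step 8
Reactants: 13 6-iodo-2-methylhex-2-ene
Product: 14 2-methyl-6-nitrohex-2-ene
Conditions: AgNO2, Et2O, 0 °C → rt, dark
Reagents that add atoms: silver nitrite ([Ag+].[O-]N=O)
Why: Victor Meyer reaction, a silver-assisted SN2 displacement of the primary iodide by nitrite at nitrogen, gives the nitroalkane (the minor nitrite ester is separated).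

Step 9
Reactants: 10 5-bromo-2-methylpent-2-ene
Product: 15 (2E)-5-bromo-2-methylpent-2-en-1-ol
Conditions: SeO2 (cat.), t-BuOOH, salicylic acid (cat.), CH2Cl2, rt
Reagents that add atoms: tert-butyl hydroperoxide (CC(C)(C)OO)
Why: Sharpless SeO2/t-BuOOH allylic oxidation (ene reaction then 2,3-sigmatropic shift) hydroxylates the E methyl group selectively and so fixes the E geometry of the future C7=C8.

Step 10
Reactants: 15 (2E)-5-bromo-2-methylpent-2-en-1-ol
Product: 16 {[(2E)-5-bromo-2-methylpent-2-en-1-yl]oxy}(tert-butyl)dimethylsilane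
Conditions: TBSCl, imidazole, CH2Cl2, rt
Reagents that add atoms: TBSCl (CC(C)(C)[Si](C)(C)Cl)
Why: Standard silylation protects the primary allylic alcohol through the enolate and hydride steps.

Step 11
Reactants: 17 ethyl 2-[bis(2-methylphenoxy)phosphoryl]acetate; 16 bromide
Product: 19 ethyl (5E)-2-[bis(2-methylphenoxy)phosphoryl]-7-{[tert-butyl(dimethyl)silyl]oxy}-6-methylhept-5-enoate, via sodium phosphonate 18 (not isolated)
Conditions: NaH, DMF, 0 °C; then 16, NaI (cat.), 50 °C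
Reagents that add atoms: none
Why: SN2 C-alkylation of the weakly basic phosphonoacetate anion by the primary bromide (iodide catalysis) gives the alpha-substituted Ando reagent.

Step 12
Reactants: 9 enal; 14 nitroalkane
Product: 20 (3R,6Z)-6-methyl-3-(5-methyl-1-nitrohex-4-en-1-yl)-8-(phenylsulfonyl)oct-6-enal
Conditions: (S)-2-[diphenyl(trimethylsilyloxy)methyl]pyrrolidine (10 mol %), PhCO2H (20 mol %), MeOH, rt; 14 (3 equiv)
Reagents that add atoms: none
Why: In this organocatalytic asymmetric Michael addition (iminium activation, Hayashi–Jørgensen type) the diphenyl(silyloxy)methyl group of the S catalyst shields one face of the E iminium ion of 9, so the nitronate of 14 adds to C1 from the open face and sets 1R; the nitro-bearing carbon forms as an inconsequential epimer mixture.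

Step 13
Reactants: 20 nitro aldehyde; 19 phosphonate
Product: 22 ethyl (2Z,5R,8Z)-2-[(3E)-5-{[tert-butyl(dimethyl)silyl]oxy}-4-methylpent-3-en-1-yl]-8-methyl-5-(5-methyl-1-nitrohex-4-en-1-yl)-10-(phenylsulfonyl)deca-2,8-dienoate, via sodium phosphonate 21 (not isolated)
Conditions: 19 (1.3 equiv), NaH, THF, 0 °C; then 20, −78 → −20 °C
Reagents that add atoms: none
Why: The Ando variant of the Horner–Wadsworth–Emmons reaction gives the Z trisubstituted enoate (C2 cis to the ester) under kinetic control, and the pre-formed anion is too weak a base to disturb the nitro group at low temperature.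

Step 14
Reactants: 22 nitro enoate
Product: 24 ethyl (2Z,5R,8Z)-2-[(3E)-5-{[tert-butyl(dimethyl)silyl]oxy}-4-methylpent-3-en-1-yl]-8-methyl-5-(5-methylhex-4-enoyl)-10-(phenylsulfonyl)deca-2,8-dienoate, via potassium nitronate 23 (not isolated)
Conditions: KOt-Bu (1.05 equiv), THF, 0 °C; then aq. TiCl3, NH4OAc (pH 5–6), rt
Reagents that add atoms: water (O)
Why: In this Nef reaction (McMurry reductive variant) TiCl3 reduces the nitronate to the imine, which hydrolyses at buffered pH to the ketone without touching the enoate, silyl ether, sulfone or the adjacent C1 centre.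

Step 15
Reactants: 24 ketone
Product: 25 ethyl (2Z,5R,8Z)-2-[(3E)-5-{[tert-butyl(dimethyl)silyl]oxy}-4-methylpent-3-en-1-yl]-8-methyl-5-(6-methylhepta-1,5-dien-2-yl)-10-(phenylsulfonyl)deca-2,8-dienoate
Conditions: Zn, CH2Br2, TiCl4, THF/CH2Cl2, 0 °C → rt
Reagents that add atoms: dibromomethane (BrCBr)
Why: Takai–Lombardo methylenation with the non-basic zinc/titanium methylene reagent converts the enolisable alpha-branched ketone to the 1,1-disubstituted alkene without epimerising C1 and leaves the ester alone.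

Step 16
Reactants: 25 ester
Product: 26 (2Z,5R,8Z)-2-[(3E)-5-{[tert-butyl(dimethyl)silyl]oxy}-4-methylpent-3-en-1-yl]-8-methyl-5-(6-methylhepta-1,5-dien-2-yl)-10-(phenylsulfonyl)deca-2,8-dien-1-ol
Conditions: i-Bu2AlH (2.5 equiv), CH2Cl2, −78 °C; aq. potassium sodium tartrate
Reagents that add atoms: none
Why: 1,2-Hydride reduction of the enoate gives the allylic alcohol with the alkene geometry retained.

Step 17
Reactants: 26 allylic alcohol
Product: 27 tert-butyl({(2Z,5R,8Z)-2-[(3E)-5-{[tert-butyl(dimethyl)silyl]oxy}-4-methylpent-3-en-1-yl]-8-methyl-5-(6-methylhepta-1,5-dien-2-yl)-10-(phenylsulfonyl)deca-2,8-dien-1-yl}oxy)diphenylsilane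
Conditions: t-BuPh2SiCl, imidazole, DMF, rt
Reagents that add atoms: TBDPSCl (CC(C)(C)[Si](Cl)(c1ccccc1)c1ccccc1)
Why: Silylation as the acid-stable TBDPS ether keeps the future CH2OH masked during ring closure and lets the TBS ether be removed selectively.

Step 18
Reactants: 27 bis-silyl ether
Product: 28 (2E,6Z,9R,12Z)-6-({[tert-butyl(diphenyl)silyl]oxy}methyl)-2,12-dimethyl-9-(6-methylhepta-1,5-dien-2-yl)-14-(phenylsulfonyl)tetradeca-2,6,12-trien-1-ol
Conditions: PPTS (cat.), MeOH, rt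
Reagents that add atoms: none
Why: Acid-catalysed methanolysis cleaves the primary TBS ether much faster than the TBDPS ether (selective desilylation).

Step 19
Reactants: 28 allylic alcohol
Product: 29 {[(2Z,5R,8Z)-2-[(3E)-5-bromo-4-methylpent-3-en-1-yl]-8-methyl-5-(6-methylhepta-1,5-dien-2-yl)-10-(phenylsulfonyl)deca-2,8-dien-1-yl]oxy}(tert-butyl)diphenylsilane
Conditions: CBr4, PPh3, CH2Cl2, 0 °C
Reagents that add atoms: carbon tetrabromide (BrC(Br)(Br)Br)
Why: Appel bromination converts the primary allylic alcohol to the bromide under neutral conditions without allylic rearrangement.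

Step 20
Reactants: 29 bromo sulfone
Product: 31 tert-butyl{[(1Z,4E,8Z,12R)-5,9-dimethyl-12-(6-methylhepta-1,5-dien-2-yl)-7-(phenylsulfonyl)cyclotetradeca-1(14),4,8-trien-1-yl]methoxy}diphenylsilane, via sodium sulfonyl carbanion 30 (not isolated)
Conditions: NaN(SiMe3)2 (1.1 equiv), THF, 0.002 M, −78 → 0 °C, slow addition
Reagents that add atoms: none
Why: Intramolecular SN2 alkylation of the allylic sulfonyl carbanion (Julia-type sulfone coupling) at high dilution closes the 14-membered ring at C9–C10 with retention of both alkene geometries; the new sulfone-bearing centre is an epimer mixture that is removed in step 21.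

Step 21
Reactants: 31 macrocyclic sulfone
Product: 32 tert-butyl{[(1Z,4E,8Z,12R)-5,9-dimethyl-12-(6-methylhepta-1,5-dien-2-yl)cyclotetradeca-1(14),4,8-trien-1-yl]methoxy}diphenylsilane
Conditions: PdCl2[Ph2P(CH2)3PPh2] (5 mol %), LiBHEt3 (3 equiv), THF, 0 °C
Reagents that add atoms: none
Why: In this palladium-catalysed reductive desulfonylation, hydride is delivered to the less substituted terminus of the pi-allyl complex (C10), which keeps the C11=C12 position and its Z geometry.

Step 22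
Reactants: 32 silyl ether
Product: 33 [(1Z,4E,8Z,12R)-5,9-dimethyl-12-(6-methylhepta-1,5-dien-2-yl)cyclotetradeca-1(14),4,8-trien-1-yl]methanol
Conditions: Bu4NF, THF, rt
Reagents that add atoms: none
Why: Fluoride-mediated desilylation frees the primary allylic alcohol and gives the target.

## Compound list

1 | nerol, (2Z)-3,7-dimethylocta-2,6-dien-1-ol | CC(C)=CCC/C(C)=C\CO | starting material
2 | (2Z)-1-bromo-3,7-dimethylocta-2,6-diene (neryl bromide) | CC(C)=CCC/C(C)=C\CBr | intermediate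
3 | sodium benzenesulfinate | [Na+].[O-]S(=O)c1ccccc1 | starting material
4 | {[(2Z)-3,7-dimethylocta-2,6-dien-1-yl]sulfonyl}benzene (neryl phenyl sulfone) | CC(C)=CCC/C(C)=C\CS(=O)(=O)c1ccccc1 | intermediate
5 | 2,2-dimethyl-3-[(3Z)-3-methyl-5-(phenylsulfonyl)pent-3-en-1-yl]oxirane (racemic) | CC1(C)OC1CC/C(C)=C\CS(=O)(=O)c1ccccc1 | intermediate
6 | (6Z)-2,6-dimethyl-8-(phenylsulfonyl)oct-6-ene-2,3-diol (racemic, not isolated) | CC(C)(O)C(O)CC/C(C)=C\CS(=O)(=O)c1ccccc1 | intermediate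
7 | (4Z)-4-methyl-6-(phenylsulfonyl)hex-4-enal | O=CCC/C(C)=C\CS(=O)(=O)c1ccccc1 | intermediate
8 | (triphenylphosphoranylidene)acetaldehyde | O=CC=P(c1ccccc1)(c1ccccc1)c1ccccc1 | starting material
9 | (2E,6Z)-6-methyl-8-(phenylsulfonyl)octa-2,6-dienal (fragment A) | O=C/C=C/CC/C(C)=C\CS(=O)(=O)c1ccccc1 | intermediate
10 | 5-bromo-2-methylpent-2-ene | CC(C)=CCCBr | starting material
11 | (4-methylpent-3-en-1-yl)magnesium bromide (not isolated) | CC(C)=CCC[Mg]Br | intermediate
12 | 5-methylhex-4-en-1-ol | CC(C)=CCCCO | intermediate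
13 | 6-iodo-2-methylhex-2-ene | CC(C)=CCCCI | intermediate
14 | 2-methyl-6-nitrohex-2-ene (fragment B) | CC(C)=CCCC[N+](=O)[O-] | intermediate
15 | (2E)-5-bromo-2-methylpent-2-en-1-ol | OC/C(C)=C/CCBr | intermediate
16 | {[(2E)-5-bromo-2-methylpent-2-en-1-yl]oxy}(tert-butyl)dimethylsilane | CC(C)(C)[Si](C)(C)OC/C(C)=C/CCBr | intermediate
17 | ethyl 2-[bis(2-methylphenoxy)phosphoryl]acetate | CCOC(=O)CP(=O)(Oc1ccccc1C)Oc1ccccc1C | starting material
18 | sodium salt of 17, carbanion at C2 (not isolated) | CCOC(=O)[CH-]P(=O)(Oc1ccccc1C)Oc1ccccc1C.[Na+] | intermediate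
19 | ethyl (5E)-2-[bis(2-methylphenoxy)phosphoryl]-7-{[tert-butyl(dimethyl)silyl]oxy}-6-methylhept-5-enoate (fragment C, racemic at C2) | CCOC(=O)C(CC/C=C(\C)CO[Si](C)(C)C(C)(C)C)P(=O)(Oc1ccccc1C)Oc1ccccc1C | intermediate
20 | (3R,6Z)-6-methyl-3-(5-methyl-1-nitrohex-4-en-1-yl)-8-(phenylsulfonyl)oct-6-enal (both epimers at the nitro carbon) | O=CC[C@@H](CC/C(C)=C\CS(=O)(=O)c1ccccc1)C([N+](=O)[O-])CCC=C(C)C | intermediate
21 | sodium salt of 19, carbanion at C2 (not isolated) | CCOC(=O)[C-](CC/C=C(\C)CO[Si](C)(C)C(C)(C)C)P(=O)(Oc1ccccc1C)Oc1ccccc1C.[Na+] | intermediate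
22 | ethyl (2Z,5R,8Z)-2-[(3E)-5-{[tert-butyl(dimethyl)silyl]oxy}-4-methylpent-3-en-1-yl]-8-methyl-5-(5-methyl-1-nitrohex-4-en-1-yl)-10-(phenylsulfonyl)deca-2,8-dienoate (both epimers at the nitro carbon) | CCOC(=O)/C(CC/C=C(\C)CO[Si](C)(C)C(C)(C)C)=C\C[C@@H](CC/C(C)=C\CS(=O)(=O)c1ccccc1)C([N+](=O)[O-])CCC=C(C)C | intermediate
23 | potassium nitronate of 22 (not isolated) | CCOC(=O)/C(CC/C=C(\C)CO[Si](C)(C)C(C)(C)C)=C\C[C@@H](CC/C(C)=C\CS(=O)(=O)c1ccccc1)C(CCC=C(C)C)=[N+]([O-])[O-].[K+] | intermediate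
24 | ethyl (2Z,5R,8Z)-2-[(3E)-5-{[tert-butyl(dimethyl)silyl]oxy}-4-methylpent-3-en-1-yl]-8-methyl-5-(5-methylhex-4-enoyl)-10-(phenylsulfonyl)deca-2,8-dienoate | CCOC(=O)/C(CC/C=C(\C)CO[Si](C)(C)C(C)(C)C)=C\C[C@@H](CC/C(C)=C\CS(=O)(=O)c1ccccc1)C(=O)CCC=C(C)C | intermediate
25 | ethyl (2Z,5R,8Z)-2-[(3E)-5-{[tert-butyl(dimethyl)silyl]oxy}-4-methylpent-3-en-1-yl]-8-methyl-5-(6-methylhepta-1,5-dien-2-yl)-10-(phenylsulfonyl)deca-2,8-dienoate | CCOC(=O)/C(CC/C=C(\C)CO[Si](C)(C)C(C)(C)C)=C\C[C@@H](CC/C(C)=C\CS(=O)(=O)c1ccccc1)C(=C)CCC=C(C)C | intermediate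
26 | (2Z,5R,8Z)-2-[(3E)-5-{[tert-butyl(dimethyl)silyl]oxy}-4-methylpent-3-en-1-yl]-8-methyl-5-(6-methylhepta-1,5-dien-2-yl)-10-(phenylsulfonyl)deca-2,8-dien-1-ol | OC/C(CC/C=C(\C)CO[Si](C)(C)C(C)(C)C)=C\C[C@@H](CC/C(C)=C\CS(=O)(=O)c1ccccc1)C(=C)CCC=C(C)C | intermediate
27 | tert-butyl({(2Z,5R,8Z)-2-[(3E)-5-{[tert-butyl(dimethyl)silyl]oxy}-4-methylpent-3-en-1-yl]-8-methyl-5-(6-methylhepta-1,5-dien-2-yl)-10-(phenylsulfonyl)deca-2,8-dien-1-yl}oxy)diphenylsilane | CC(C)(C)[Si](c1ccccc1)(c1ccccc1)OC/C(CC/C=C(\C)CO[Si](C)(C)C(C)(C)C)=C\C[C@@H](CC/C(C)=C\CS(=O)(=O)c1ccccc1)C(=C)CCC=C(C)C | intermediate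
28 | (2E,6Z,9R,12Z)-6-({[tert-butyl(diphenyl)silyl]oxy}methyl)-2,12-dimethyl-9-(6-methylhepta-1,5-dien-2-yl)-14-(phenylsulfonyl)tetradeca-2,6,12-trien-1-ol | CC(C)(C)[Si](c1ccccc1)(c1ccccc1)OC/C(CC/C=C(\C)CO)=C\C[C@@H](CC/C(C)=C\CS(=O)(=O)c1ccccc1)C(=C)CCC=C(C)C | intermediate
29 | {[(2Z,5R,8Z)-2-[(3E)-5-bromo-4-methylpent-3-en-1-yl]-8-methyl-5-(6-methylhepta-1,5-dien-2-yl)-10-(phenylsulfonyl)deca-2,8-dien-1-yl]oxy}(tert-butyl)diphenylsilane | CC(C)(C)[Si](c1ccccc1)(c1ccccc1)OC/C(CC/C=C(\C)CBr)=C\C[C@@H](CC/C(C)=C\CS(=O)(=O)c1ccccc1)C(=C)CCC=C(C)C | intermediate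
30 | sodium salt of 29, carbanion at the sulfone-bearing carbon (not isolated) | CC(C)(C)[Si](c1ccccc1)(c1ccccc1)OC/C(CC/C=C(\C)CBr)=C\C[C@@H](CC/C(C)=C\[CH-]S(=O)(=O)c1ccccc1)C(=C)CCC=C(C)C.[Na+] | intermediate
31 | tert-butyl{[(1Z,4E,8Z,12R)-5,9-dimethyl-12-(6-methylhepta-1,5-dien-2-yl)-7-(phenylsulfonyl)cyclotetradeca-1(14),4,8-trien-1-yl]methoxy}diphenylsilane (both epimers at the sulfone carbon) | C=C(CCC=C(C)C)[C@H]1C/C=C(\CO[Si](c2ccccc2)(c2ccccc2)C(C)(C)C)CC/C=C(\C)CC(S(=O)(=O)c2ccccc2)/C=C(/C)CC1 | intermediate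
32 | tert-butyl{[(1Z,4E,8Z,12R)-5,9-dimethyl-12-(6-methylhepta-1,5-dien-2-yl)cyclotetradeca-1(14),4,8-trien-1-yl]methoxy}diphenylsilane | C=C(CCC=C(C)C)[C@H]1C/C=C(\CO[Si](c2ccccc2)(c2ccccc2)C(C)(C)C)CC/C=C(\C)CC/C=C(/C)CC1 | intermediate
33 | [(1Z,4E,8Z,12R)-5,9-dimethyl-12-(6-methylhepta-1,5-dien-2-yl)cyclotetradeca-1(14),4,8-trien-1-yl]methanol (CNP0217603.2) | C=C(CCC=C(C)C)[C@H]1C/C=C(\CO)CC/C=C(\C)CC/C=C(/C)CC1 | target

## Step count and risks

Total steps: 22. Longest linear sequence: 16 (steps 1–5, then 12–22); fragment B takes 3 steps (6–8) and fragment C takes 3 steps (9–11).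

The three steps most likely to fail:

Step 12 (key Michael addition). A higher nitroalkane on an aliphatic enal may react slowly or with eroded enantioselectivity. The fallback sets out from 9 and comes back at 24. Nitromethane, the best-behaved donor for this catalyst, is added to 9 to give the nitromethyl aldehyde F1. Ando olefination of F1 with 19 gives the nitromethyl enoate F2. A McMurry–Nef reaction (KOt-Bu; aq. TiCl3, NH4OAc) converts F2 to the alpha-branched aldehyde F3, which is used at once. Grignard reagent 11 in the presence of CeCl3 at −78 °C adds to F3 to give the secondary alcohol F4, and Dess–Martin oxidation of F4 gives ketone 24. The side chain is thus attached by carbonyl addition instead of being carried by the Michael donor.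

Step 14 (Nef reaction). The hindered secondary nitronate next to C1 may stall at the oxime stage or give low conversion with TiCl3. The fallback sets out from 22 and comes back at 24. The nitro group is first reduced with SnCl2, PhSH and Et3N to the isolable ketoxime F5. Transoximation of F5 with aqueous glyoxylic acid (NaOAc buffer) then releases ketone 24 under nearly neutral conditions.

Step 20 (macrocyclisation). The strongly basic sulfonyl carbanion may oligomerise or cyclise in low yield. The fallback sets out from 27 and comes back at 31. The sulfone carbon of 27 is acylated (LiN(i-Pr)2, 2.2 equiv; ClCO2Me) to give the sulfonyl ester F6. Selective desilylation (PPTS, MeOH) gives the alcohol F7, and Appel bromination gives the bromide F8. The doubly stabilised, soft carbanion of F8 is cyclised with Cs2CO3 in DMF at high dilution to the macrocyclic sulfonyl ester F9. Krapcho dealkoxycarbonylation of F9 (LiCl, wet DMSO, 130 °C) gives 31.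

## Further compounds

F1 | step 12 | (3R,6Z)-6-methyl-3-(nitromethyl)-8-(phenylsulfonyl)oct-6-enal | O=CC[C@@H](CC/C(C)=C\CS(=O)(=O)c1ccccc1)C[N+](=O)[O-]
F2 | step 12 | ethyl (2Z,5R,8Z)-2-[(3E)-5-{[tert-butyl(dimethyl)silyl]oxy}-4-methylpent-3-en-1-yl]-8-methyl-5-(nitromethyl)-10-(phenylsulfonyl)deca-2,8-dienoate | CCOC(=O)/C(CC/C=C(\C)CO[Si](C)(C)C(C)(C)C)=C\C[C@@H](CC/C(C)=C\CS(=O)(=O)c1ccccc1)C[N+](=O)[O-]
F3 | step 12 | ethyl (2Z,5R,8Z)-2-[(3E)-5-{[tert-butyl(dimethyl)silyl]oxy}-4-methylpent-3-en-1-yl]-5-formyl-8-methyl-10-(phenylsulfonyl)deca-2,8-dienoate | CCOC(=O)/C(CC/C=C(\C)CO[Si](C)(C)C(C)(C)C)=C\C[C@@H](CC/C(C)=C\CS(=O)(=O)c1ccccc1)C=O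
F4 | step 12 | ethyl (2Z,5R,8Z)-2-[(3E)-5-{[tert-butyl(dimethyl)silyl]oxy}-4-methylpent-3-en-1-yl]-5-(1-hydroxy-5-methylhex-4-en-1-yl)-8-methyl-10-(phenylsulfonyl)deca-2,8-dienoate (both carbinol epimers) | CCOC(=O)/C(CC/C=C(\C)CO[Si](C)(C)C(C)(C)C)=C\C[C@@H](CC/C(C)=C\CS(=O)(=O)c1ccccc1)C(O)CCC=C(C)C
F5 | step 14 | ethyl (2Z,5R,8Z)-2-[(3E)-5-{[tert-butyl(dimethyl)silyl]oxy}-4-methylpent-3-en-1-yl]-5-[1-(hydroxyimino)-5-methylhex-4-en-1-yl]-8-methyl-10-(phenylsulfonyl)deca-2,8-dienoate | CCOC(=O)/C(CC/C=C(\C)CO[Si](C)(C)C(C)(C)C)=C\C[C@@H](CC/C(C)=C\CS(=O)(=O)c1ccccc1)C(CCC=C(C)C)=NO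
F6 | step 20 | derivative of 27 carrying CO2Me on the sulfone-bearing carbon (both epimers there) | CC(C)(C)[Si](c1ccccc1)(c1ccccc1)OC/C(CC/C=C(\C)CO[Si](C)(C)C(C)(C)C)=C\C[C@@H](CC/C(C)=C\C(C(=O)OC)S(=O)(=O)c1ccccc1)C(=C)CCC=C(C)C
F7 | step 20 | derivative of 28 carrying CO2Me on the sulfone-bearing carbon (both epimers there) | CC(C)(C)[Si](c1ccccc1)(c1ccccc1)OC/C(CC/C=C(\C)CO)=C\C[C@@H](CC/C(C)=C\C(C(=O)OC)S(=O)(=O)c1ccccc1)C(=C)CCC=C(C)C
F8 | step 20 | derivative of 29 carrying CO2Me on the sulfone-bearing carbon (both epimers there) | CC(C)(C)[Si](c1ccccc1)(c1ccccc1)OC/C(CC/C=C(\C)CBr)=C\C[C@@H](CC/C(C)=C\C(C(=O)OC)S(=O)(=O)c1ccccc1)C(=C)CCC=C(C)C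
F9 | step 20 | derivative of 31 carrying CO2Me on the sulfone-bearing ring carbon (both epimers there) | C=C(CCC=C(C)C)[C@H]1C/C=C(\CO[Si](c2ccccc2)(c2ccccc2)C(C)(C)C)CC/C=C(\C)CC(C(=O)OC)(S(=O)(=O)c2ccccc2)/C=C(/C)CC1
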